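(The readings are calculated with made-up constants, noise included.)

**Early readings.** Early on I wanted one thing from these runs: how fast target first appeared.

| flask | substrate | gas phase | remark | time |
|---|---|---|---|---|
| grey | 0.050 M | 59 mM (held) | run made earlier |  |
| green | 0.20 M | 59 mM (held) | run made earlier |  |
| flask | 0.10 M | 59 mM (held) |  | 3.0 h |

| run | time / h | target / % |
|---|---|---|
| grey | 0.250 | 6.9 |
| grey | 0.417 | 12.2 |
| grey | 0.833 | 19.1 |
| grey | 1.50 | 27.7 |
| grey | 3.00 | 33.5 |
| green | 0.250 | 9.6 |
| green | 0.833 | 13.9 |
| green | 1.33 | 16.6 |
| green | 2.00 | 15.9 |
| green | 3.00 | 18.7 |

(readings scatter by 1 percentage point)

- at the start none of the gas phase is in solution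

- alder: doubling the transfer coefficient of the gas phase, all else as stated
- ash: doubling the saturation concentration of gas phase, all else as stated

- amount of target at 3.0 h, in percent of the substrate charged
- the change that raises the amount of target at 3.0 h, in percent of the substrate charged most ("none" if none brings more than 2 percentage points) (alder / ash / none)
- amount of target at 3.0 h, in percent of the substrate charged, after alder

**Main step.** With the gas phase held, I treated substrate going to target as pseudo-first-order. The first readings at 0.250 h of the grey and green runs gave a mean early constant of 0.330 /h. On that reckoning, with no loss counted, the flask stood at 62.8% at 3.0 h.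

**Fixed loss.** Next I added a loss at a fixed rate per substrate. With both steps first order in substrate and the gas phase held, it gave one yield at a given time whatever the loading, so I took the mean of the two runs at 3.0 h, 26.1%. But those runs stood 15 percentage points apart, with a scatter of 1 point.

**Loading loss.** So I added a loss that grows with loading, measured by the loading exponent: the logarithm of the yield ratio of two runs at one time and one saturation concentration of gas phase, divided by the logarithm of their loading ratio. The reading was 0.421, with the scatter of its two readings. Stepping from the grey run to the flask gave me 25.0%.

**The forecast.** It said 26% (range 22% to 30%), 1.00 point above my reckoning, 27.5% after alder (range 23% to 34%), and ash as the best change. Its ground against alder was that “transfer is fairly fast and gas is near saturation”.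

**The result.** The flask gave 26.5%, 1.5 points above what the exponent 0.421 gave me. Ash added 15 points and alder 0.18 points, leaving 26.7% after alder, so ash was best.

    substrate + target → side product B (k = 0.140 /M/min)
    substrate + dissolved gas ⇌ target (K = 420 /M, k = 0.110 /M/min)
    gas phase ⇌ dissolved gas, rate k3*(csat - [dissolved gas]) (kL = 0.530 /min)
    substrate → side product A (k = 0.00580 /min)

**Target's loss.** With concentrations as charged, the half-life of target by reaction with substrate to side product B was 0.83 h, shorter than the 3.0 h of the run. At 3.00 h, with substrate at 7.12%, that half-life was 12 h, longer than the run.

**Second flask.** For the neighbour charged with 0.040 M of substrate, the exponent gave 36.8%. The computed result there was 35.5%.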